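**The vessel.** In the stirred vessel, target forms when open intermediate, made from starting material and reagent, meets second intermediate, made from reagent and partner.

in all of them: starting material 0.020 M

|  | partner | reagent | protic impurity | remark | time |
|---|---|---|---|---|---|
| oak | 0.022 M | 0.050 M | 2 mM | run made earlier |  |
| ash | 0.022 M | 0.050 M | 1.3 mM | run made earlier |  |
| cedar | 0.022 M | 0.050 M | 3 mM | run made earlier |  |
| winter | 0.0220 M (fed, over 40 h) | 0.0500 M | 2.00 mM | all else is in the flask from the start; the feed brings no volume worth counting | 50 h |
| summer | 0.0220 M | 0.0500 M | 2.00 mM | everything together at the start | 50 h |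
| spring | 0.0220 M | 0.0500 M (fed, over 40 h) | 2.00 mM | all else is in the flask from the start; the feed brings no volume worth counting | 50 h |
| autumn | 0.0220 M | 0.0500 M (in portions, 3, over 40 h) | 2.00 mM | first portion at the start, last at 40 h | 50 h |

- oak (time / h: target / %, starting material / %): 2.50: 0, 89.7; 4.00: 0, 83.9; 6.00: 0, 77.2; 10.0: 1.7, 65.8; 20.0: 3.9, 47.2; 30.0: 7.5, 33.8
- ash (time / h: target / %, starting material / %): 2.00: 0, 91.5; 6.00: 0.8, 77.2; 10.0: 1.3, 66.3; 15.0: 2.8, 55.3; 25.0: 5.4, 39.8; 30.0: 7.0, 34.5
- cedar (time / h: target / %, starting material / %): 5.00: 0.9, 81.3; 10.0: 0.8, 65.7; 15.0: 1.9, 55.2; 20.0: 3.2, 46.4; 25.0: 4.6, 39.0; 30.0: 6.7, 34.0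

(each reading ± 0.5 percentage points)

- in percentages every species weighs as the starting material in it: one side product counts as two
- steps under discussion: starting material + reagent -> open intermediate; reagent + partner -> second intermediate; open intermediate + second intermediate -> target; partner + protic impurity -> quenched reagent; partner <-> dormant form; starting material + target -> side product

- the flask with the highest amount of target, in percent of the starting material charged ("all alike" if they lie within 1.5 percentage points) (winter / summer / spring / autumn / all alike)
- final target, as a percentage of the starting material charged, in winter
- final target, as a percentage of the starting material charged, in summer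
- final target, as a percentage of the starting material charged, in spring
- final target, as a percentage of the starting material charged, in autumn

**Lag exponent.** Oak has the charges of summer, and its target rises from 3.9 % at 20.0 h to 7.5 % at 30.0 h. This curve, which starts with a lag (induction period), reads as target growing with time to the power n = 1.61, with the scatter of those readings in it. Carried on to 50 h, it gives us 17.1 % for summer.

**Kept share.** A steady feed over 40 h arrives on average 20.0 h late, and so do the autumn portions if evenly spaced. We therefore fold the recipe into the kept share, the fraction of the run that the average charge spends in the flask, which is one minus the mean delay divided by the run time, here 0.600. Winter, spring and autumn have this same number, so it can't separate them, and the steps have to do that. Reagent enters the steps to both intermediates, but partner enters the step to the second. Giving each delayed intermediate an equal part of n, we reckon 7.50 % for spring and autumn and 11.3 % for winter.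

**The forecast.** The forecast held that “anything that delays either one costs yield”. It named summer at 16 %, with winter 8.5 %, autumn 6.5 % and spring 5 %, so its winter stands lower than ours.

**The flasks.** The highest is summer at 16.2 %, then winter 10.3 %, spring 6.69 % and autumn 6.48 %.

    starting material + reagent → open intermediate (k = 2.60 × 10⁻⁴ M⁻¹ s⁻¹)
    reagent + partner → second intermediate (k = 2.20 × 10⁻⁴ M⁻¹ s⁻¹)
    open intermediate + second intermediate → target (k = 4.70 × 10⁻⁴ M⁻¹ s⁻¹)
    partner + protic impurity → quenched reagent (k = 0.00130 M⁻¹ s⁻¹)
    partner ⇌ dormant form (K = 0.730, k = 6.20 × 10⁻⁵ s⁻¹)
    starting material + target → side product (k = 9.10 × 10⁻⁴ M⁻¹ s⁻¹)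

**What ran.** In summer, by 50.0 h, open intermediate stood at 53.8 % of the starting material charged, beside 0.00656 M of second intermediate, while target stood at 16.2 %. Meanwhile target met starting material and side product reached 12.2 %, the half-life of target by that step alone, with starting material as charged, being 11 h, shorter than 50 h. Winter dosed over 12.0 h has a kept share of 0.880, which on summer's result gives 14.6 %, and that flask ends at 14.9 %.

Readings and results are simulated for substances that don't exist; the scatter is artificial.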